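**Strategy.** Ring A is treated as the dehydrogenated form of a cyclohexane-1,3-dione: C2–O and C4–O are its two carbonyls, C1 carries the carboxyl carbon, and C6 is bonded to C1′ of a side chain whose only stereocentre, C2′, is made beforehand. One operation, a base-mediated Michael–Claisen annulation of benzyl acetoacetate onto an (E)-enoate, forges C1–C6 and C3–C4 and closes the carbocycle, so no aromatic substitution is needed to position any substituent. The enoate is a benzyl hexadec-2-enoate bearing an (R)-silyl ether at C5 and a benzyl ether at C16, made by asymmetric allylboration and cross-metathesis. Aromatisation, phenol benzylation, silyl-to-acetyl exchange and one global hydrogenolysis finish the synthesis.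

Key step: step 6

Remarks on the chemistry (assumptions):
- Numbering: ring A has the carboxyl group on C1, oxygens on C2 and C4, and the side chain on C6. The side chain runs from C1′ (ArCH2) to C13′ (CH2OH); C2′ of the target is (R).
- The C2′ oxygen is carried as a tert-butyldiphenylsilyl ether. It is as inert to alkoxide as the smaller trialkylsilyl ethers, but it is the one most likely to outlast the HBr set free in warm DMF in step 7.
- Every group that must fall at the end is benzyl, so one hydrogenolysis suffices and all ester exchange with benzyloxide in step 6 is degenerate.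
- Base in step 6 is more than one equivalent overall, because the cyclic β-dicarbonyl product is a vinylogous acid and keeps one equivalent as its sodium salt.
- Step 6 creates C1 and C6 as sp3 centres without control (diastereomers and enol tautomers). This is harmless: both become sp2 in step 7.
- NaOCH2Ph is used as the commercial 1.0 M solution in benzyl alcohol.

Step 1
Reactants: 1 dodecane-1,12-diol
Product: 2 12-(benzyloxy)dodecan-1-ol
Conditions: NaH (1.0 equiv), BnBr (1.0 equiv), Bu4NI (cat.), THF/DMF, 0 °C → rt; 1 in excess (2 equiv)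
Reagents that add atoms: benzyl bromide, BrCc1ccccc1
Why: Williamson etherification of a symmetrical diol used in excess should give mainly the monoether, which is separated from recovered diol and a little bis-ether by chromatography.

Step 2
Reactants: 2 12-(benzyloxy)dodecan-1-ol
Product: 3 12-(benzyloxy)dodecanal
Conditions: TEMPO (2,2,6,6-tetramethylpiperidin-1-oxyl, cat.), PhI(OAc)2, CH2Cl2, rt
Reagents that add atoms: none
Why: Oxoammonium-mediated (TEMPO) oxidation of a primary alcohol stops at the aldehyde and leaves the benzyl ether untouched.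

Step 3
Reactants: 3 12-(benzyloxy)dodecanal
Product: 5 (R)-15-(benzyloxy)pentadec-1-en-4-ol, via borinate ester 4 (not isolated)
Conditions: (−)-Ipc2BOMe, allylMgBr, Et2O, 0 °C → rt; then 3, −78 °C; then 3 M NaOH, 30 % H2O2, rt
Reagents that add atoms: allylmagnesium bromide, C=CC[Mg]Br
Why: Brown asymmetric allylboration through a closed chair (Zimmerman–Traxler) transition state, in which the isopinocampheyl groups of the (+)-α-pinene series direct the allyl group to the Si face of an unbranched aldehyde; this sets the (R)-carbinol that becomes C2′, and alkaline peroxide then cleaves the borinate.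

Step 4
Reactants: 5 (R)-15-(benzyloxy)pentadec-1-en-4-ol
Product: 6 (R)-{[15-(benzyloxy)pentadec-1-en-4-yl]oxy}(tert-butyl)diphenylsilane
Conditions: TBDPSCl, imidazole, 4-(dimethylamino)pyridine (cat.), DMF, rt → 40 °C
Reagents that add atoms: tert-butyl(chloro)diphenylsilane, CC(C)(C)[Si](Cl)(c1ccccc1)c1ccccc1
Why: Imidazole-promoted O-silylation of a secondary alcohol with retention at carbon (the C–O bond is not touched) gives an ether that tolerates alkoxide, HBr in DMF and carbonate, yet falls to fluoride.

Step 5
Reactants: 6 (R)-{[15-(benzyloxy)pentadec-1-en-4-yl]oxy}(tert-butyl)diphenylsilane; 7 benzyl acrylate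
Product: 8 benzyl (R,E)-16-(benzyloxy)-5-[(tert-butyldiphenylsilyl)oxy]hexadec-2-enoate
Conditions: 7 (3 equiv), second-generation Grubbs catalyst RuCl2(=CHPh)(PCy3)(H2IMes) (5 mol %), CH2Cl2, 40 °C
Reagents that add atoms: none
Why: Olefin cross-metathesis between an unhindered terminal alkene and an electron-poor acrylate is selective for the (E)-configured cross product with loss of ethylene, and the stereocentre is remote from the reacting alkene.

Step 6
Reactants: 8 benzyl (R,E)-16-(benzyloxy)-5-[(tert-butyldiphenylsilyl)oxy]hexadec-2-enoate; 9 benzyl acetoacetate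
Product: 11 benzyl 6-{(R)-13-(benzyloxy)-2-[(tert-butyldiphenylsilyl)oxy]tridecyl}-2,4-dioxocyclohexane-1-carboxylate (ring diastereomers in equilibrium with enol forms), via Michael adduct 10 (not isolated)
Conditions: 9 (1.3 equiv), NaOCH2Ph (1.0 M in PhCH2OH, 0.2 equiv), THF, 45 °C until 8 is consumed; then NaOCH2Ph (further 1.3 equiv), 65 °C; AcOH, 0 °C
Reagents that add atoms: none
Why: The sodium enolate of 9 adds through its central carbon (C1) to the enoate β-carbon of 8 (C6), proton transfer gives the stabilised enolate of adduct 10, and once the alkoxide charge is raised the methyl-derived enolate (C3) attacks the side-chain benzyl ester (C4), expels benzyloxide and the cyclic product is deprotonated at once, which pulls the preceding equilibria forward and is why more than one equivalent of base is used. The closest known reaction is the Michael–Claisen (Dieckmann-type) annulation of acetoacetates with crotonates that gives dihydroorsellinates. The ring closes by a 6-(enolendo)-exo-trig acyl substitution; any other enolate and carbonyl pair in 10 would give a four-membered ring, so only the carbocycle of ring A can form. C1 and C6 become sp3 stereocentres without any controlling element and are expected as a mixture, which does not matter because both are flattened in step 7, while C2′ carries no acidic hydrogen and keeps its configuration. The selectivity that is needed is conjugate addition ahead of γ-deprotonation of 8 and vinylogous loss of the silyloxy group; it is secured by keeping 9 in excess over alkoxide in the first stage, so that the only base present is the weakly basic keto ester enolate, and by adding the full charge of alkoxide only when no enoate is left. Benzyl esters on both partners together with benzyloxide as base make every ester exchange degenerate.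

Step 7
Reactants: 11 benzyl 6-{(R)-13-(benzyloxy)-2-[(tert-butyldiphenylsilyl)oxy]tridecyl}-2,4-dioxocyclohexane-1-carboxylate
Product: 14 benzyl 6-{(R)-13-(benzyloxy)-2-[(tert-butyldiphenylsilyl)oxy]tridecyl}-2,4-dihydroxybenzoate, via 3-bromo dione 12 (not isolated), via 1-bromo dione 13 (not isolated)
Conditions: Br2 (1.0 equiv), DMF, 0 °C; then 70 °C
Reagents that add atoms: none
Why: Bromination–dehydrobromination aromatisation, known for 6-alkyl-2,4-dioxocyclohexane-1-carboxylates: bromine enters at C3 between the carbonyls, is relayed by HBr to an α-carbon with a β-hydrogen (drawn at C1), HBr is lost across C1–C6 and enolisation gives the resorcylate, while DMF buffers the HBr and exactly one equivalent of Br2 limits ring bromination.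

Step 8
Reactants: 14 benzyl 6-{(R)-13-(benzyloxy)-2-[(tert-butyldiphenylsilyl)oxy]tridecyl}-2,4-dihydroxybenzoate
Product: 15 benzyl 2,4-bis(benzyloxy)-6-{(R)-13-(benzyloxy)-2-[(tert-butyldiphenylsilyl)oxy]tridecyl}benzoate
Conditions: BnBr (2.5 equiv), K2CO3 (3 equiv), Bu4NI (cat.), DMF, 60–70 °C
Reagents that add atoms: benzyl bromide, BrCc1ccccc1
Why: Williamson O-benzylation of both phenoxides, with heating so that the hydrogen-bonded C2 hydroxyl also reacts; the silyl ether and the benzyl ester are inert to carbonate.

Step 9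
Reactants: 15 benzyl 2,4-bis(benzyloxy)-6-{(R)-13-(benzyloxy)-2-[(tert-butyldiphenylsilyl)oxy]tridecyl}benzoate
Product: 16 benzyl 2,4-bis(benzyloxy)-6-[(R)-13-(benzyloxy)-2-hydroxytridecyl]benzoate
Conditions: HF·pyridine, pyridine, THF, 0 °C → rt; NaHCO3 work-up, used at once
Reagents that add atoms: none
Why: Fluoride-driven cleavage of the Si–O bond (formation of the strong Si–F bond) in a pyridine-buffered medium, which offers neither the alkoxide nor the strong acid that would promote attack of the freed C2′ hydroxyl on the neighbouring ester; the C2′–O bond is not broken, so the configuration is retained.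

Step 10
Reactants: 16 benzyl 2,4-bis(benzyloxy)-6-[(R)-13-(benzyloxy)-2-hydroxytridecyl]benzoate
Product: 17 benzyl 6-[(R)-2-acetoxy-13-(benzyloxy)tridecyl]-2,4-bis(benzyloxy)benzoate
Conditions: Ac2O, pyridine, 4-(dimethylamino)pyridine (cat.), CH2Cl2, 0 °C
Reagents that add atoms: acetic anhydride, CC(=O)OC(C)=O
Why: Nucleophile-catalysed acylation of the only free hydroxyl is fast at 0 °C and should outpace lactonisation, and it proceeds with retention at C2′.

Step 11
Reactants: 17 benzyl 6-[(R)-2-acetoxy-13-(benzyloxy)tridecyl]-2,4-bis(benzyloxy)benzoate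
Product: 18 2-[(R)-2-acetoxy-13-hydroxytridecyl]-4,6-dihydroxybenzoic acid (CNP0361881.1)
Conditions: H2 (1 atm), Pd/C (10 %), EtOAc/EtOH, rt
Reagents that add atoms: none
Why: Catalytic hydrogenolysis removes the benzyl ester, both aryl benzyl ethers and the alkyl benzyl ether in one operation, while the acetate, the arene and the stereocentre are inert under neutral conditions at room temperature, which also avoids decarboxylation of the resorcylic acid.

**Compound list**

1 | dodecane-1,12-diol | OCCCCCCCCCCCCO | starting material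
2 | 12-(benzyloxy)dodecan-1-ol | OCCCCCCCCCCCCOCc1ccccc1 | intermediate
3 | 12-(benzyloxy)dodecanal | O=CCCCCCCCCCCCOCc1ccccc1 | intermediate
4 | (R)-15-(benzyloxy)pentadec-1-en-4-yl diisopinocampheylborinate (isopinocampheyl groups of the (+)-α-pinene series) | C=CC[C@@H](CCCCCCCCCCCOCc1ccccc1)OB([C@@H]1C[C@@H]2C[C@H]([C@H]1C)C2(C)C)[C@@H]1C[C@@H]2C[C@H]([C@H]1C)C2(C)C | intermediate
5 | (R)-15-(benzyloxy)pentadec-1-en-4-ol | O[C@H](CCCCCCCCCCCOCc1ccccc1)CC=C | intermediate
6 | (R)-{[15-(benzyloxy)pentadec-1-en-4-yl]oxy}(tert-butyl)diphenylsilane | CC(C)(C)[Si](c1ccccc1)(c1ccccc1)O[C@H](CCCCCCCCCCCOCc1ccccc1)CC=C | intermediate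
7 | benzyl acrylate | C=CC(=O)OCc1ccccc1 | starting material
8 | benzyl (R,E)-16-(benzyloxy)-5-[(tert-butyldiphenylsilyl)oxy]hexadec-2-enoate | CC(C)(C)[Si](c1ccccc1)(c1ccccc1)O[C@H](CCCCCCCCCCCOCc1ccccc1)C/C=C/C(=O)OCc1ccccc1 | intermediate
9 | benzyl acetoacetate (benzyl 3-oxobutanoate) | CC(=O)CC(=O)OCc1ccccc1 | starting material
10 | dibenzyl 2-acetyl-3-{(R)-13-(benzyloxy)-2-[(tert-butyldiphenylsilyl)oxy]tridecyl}pentanedioate (diastereomers at C2 and C3) | CC(C)(C)[Si](c1ccccc1)(c1ccccc1)O[C@H](CCCCCCCCCCCOCc1ccccc1)CC(CC(=O)OCc1ccccc1)C(C(C)=O)C(=O)OCc1ccccc1 | intermediate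
11 | benzyl 6-{(R)-13-(benzyloxy)-2-[(tert-butyldiphenylsilyl)oxy]tridecyl}-2,4-dioxocyclohexane-1-carboxylate (ring diastereomers, largely enolised) | CC(C)(C)[Si](c1ccccc1)(c1ccccc1)O[C@H](CCCCCCCCCCCOCc1ccccc1)CC1CC(=O)CC(=O)C1C(=O)OCc1ccccc1 | intermediate
12 | benzyl 3-bromo-6-{(R)-13-(benzyloxy)-2-[(tert-butyldiphenylsilyl)oxy]tridecyl}-2,4-dioxocyclohexane-1-carboxylate | CC(C)(C)[Si](c1ccccc1)(c1ccccc1)O[C@H](CCCCCCCCCCCOCc1ccccc1)CC1CC(=O)C(Br)C(=O)C1C(=O)OCc1ccccc1 | intermediate
13 | benzyl 1-bromo-6-{(R)-13-(benzyloxy)-2-[(tert-butyldiphenylsilyl)oxy]tridecyl}-2,4-dioxocyclohexane-1-carboxylate | CC(C)(C)[Si](c1ccccc1)(c1ccccc1)O[C@H](CCCCCCCCCCCOCc1ccccc1)CC1CC(=O)CC(=O)C1(Br)C(=O)OCc1ccccc1 | intermediate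
14 | benzyl 6-{(R)-13-(benzyloxy)-2-[(tert-butyldiphenylsilyl)oxy]tridecyl}-2,4-dihydroxybenzoate | CC(C)(C)[Si](c1ccccc1)(c1ccccc1)O[C@H](CCCCCCCCCCCOCc1ccccc1)Cc1cc(O)cc(O)c1C(=O)OCc1ccccc1 | intermediate
15 | benzyl 2,4-bis(benzyloxy)-6-{(R)-13-(benzyloxy)-2-[(tert-butyldiphenylsilyl)oxy]tridecyl}benzoate | CC(C)(C)[Si](c1ccccc1)(c1ccccc1)O[C@H](CCCCCCCCCCCOCc1ccccc1)Cc1cc(OCc2ccccc2)cc(OCc2ccccc2)c1C(=O)OCc1ccccc1 | intermediate
16 | benzyl 2,4-bis(benzyloxy)-6-[(R)-13-(benzyloxy)-2-hydroxytridecyl]benzoate | O[C@H](CCCCCCCCCCCOCc1ccccc1)Cc1cc(OCc2ccccc2)cc(OCc2ccccc2)c1C(=O)OCc1ccccc1 | intermediate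
17 | benzyl 6-[(R)-2-acetoxy-13-(benzyloxy)tridecyl]-2,4-bis(benzyloxy)benzoate | CC(=O)O[C@H](CCCCCCCCCCCOCc1ccccc1)Cc1cc(OCc2ccccc2)cc(OCc2ccccc2)c1C(=O)OCc1ccccc1 | intermediate
18 | 2-[(R)-2-acetoxy-13-hydroxytridecyl]-4,6-dihydroxybenzoic acid (CNP0361881.1) | CC(=O)O[C@H](CCCCCCCCCCCO)Cc1cc(O)cc(O)c1C(=O)O | target

**Totals.** Total step count: 11. Longest linear sequence: 11 steps (1 to 18); 7 and 9 are purchased.

**Steps most likely to fail**

Step 6. What may go wrong: alkoxide removes a γ-hydrogen of enoate 8 faster than the keto ester enolate adds, and the dienolate expels the silyloxy group to leave a dienoate; or the conjugate addition stays too slow and reversible for ring closure to follow. The fallback builds the same ring from a different bond set. Setting out from 6, cross-metathesis with methyl vinyl ketone (second-generation Grubbs catalyst, CH2Cl2, 40 °C) should give the enone (R,E)-17-(benzyloxy)-6-[(tert-butyldiphenylsilyl)oxy]heptadec-3-en-2-one F1. This is a much stronger acceptor, to which dibenzyl malonate adds at 0 °C under catalytic NaOCH2Ph to give dibenzyl 2-{(6R)-17-(benzyloxy)-6-[(tert-butyldiphenylsilyl)oxy]-2-oxoheptadecan-4-yl}propanedioate F2. Stoichiometric NaOCH2Ph at 60 °C then lets the methyl ketone enolate attack one malonate ester (C2–C3 in place of C3–C4). This is the known malonate–enone route to 6-alkyl dihydroresorcylates, and it comes back to the route at 11.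

Step 7. What may go wrong: transfer of bromine to the electron-rich arene as it forms, or acid-promoted erosion of the silyl ether at the elevated temperature, after which the freed hydroxyl closes onto the ester. The fallback is a dehydrogenation without halogen or acid. Setting out from 11, Me3SiOTf and Et3N (CH2Cl2, 0 °C) should give the bis(silyl) dienol ether benzyl 6-{(R)-13-(benzyloxy)-2-[(tert-butyldiphenylsilyl)oxy]tridecyl}-2,4-bis[(trimethylsilyl)oxy]cyclohexa-1,3-diene-1-carboxylate F3. 2,3-Dichloro-5,6-dicyano-1,4-benzoquinone with 2,6-lutidine in toluene at room temperature abstracts hydride from the allylic ring positions and should give the aryl bis(silyl ether) benzyl 6-{(R)-13-(benzyloxy)-2-[(tert-butyldiphenylsilyl)oxy]tridecyl}-2,4-bis[(trimethylsilyl)oxy]benzoate F4. Its aryl silyl ethers are hydrolysed with aqueous citric acid in THF, and the sequence comes back to the route at 14.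

Step 9. What may go wrong: intramolecular transesterification, in which the liberated C2′ hydroxyl attacks the neighbouring benzyl ester and closes a six-membered lactone (a 3,4-dihydroisocoumarin) irreversibly. In the fallback the alcohol is unmasked at a stage where the ester is a poorer electrophile, and acetyl serves as the phenol protection. Setting out from 14, whose ester carbonyl is conjugated with the dihydroxyarene, HF·pyridine should give the triol benzyl 6-[(R)-13-(benzyloxy)-2-hydroxytridecyl]-2,4-dihydroxybenzoate F5. Ac2O, pyridine and catalytic 4-(dimethylamino)pyridine convert it into the triacetate benzyl 2,4-diacetoxy-6-[(R)-2-acetoxy-13-(benzyloxy)tridecyl]benzoate F6. Hydrazine acetate in DMF cleaves only the two far more labile aryl acetates and should give benzyl 6-[(R)-2-acetoxy-13-(benzyloxy)tridecyl]-2,4-dihydroxybenzoate F7. Hydrogenolysis of its benzyl ester and benzyl ether (H2, Pd/C, EtOAc) comes back to the route at 18.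

Further compounds
F1 | step 6 | (R,E)-17-(benzyloxy)-6-[(tert-butyldiphenylsilyl)oxy]heptadec-3-en-2-one | CC(C)(C)[Si](c1ccccc1)(c1ccccc1)O[C@H](CCCCCCCCCCCOCc1ccccc1)C/C=C/C(C)=O
F2 | step 6 | dibenzyl 2-{(6R)-17-(benzyloxy)-6-[(tert-butyldiphenylsilyl)oxy]-2-oxoheptadecan-4-yl}propanedioate | CC(C)(C)[Si](c1ccccc1)(c1ccccc1)O[C@H](CCCCCCCCCCCOCc1ccccc1)CC(CC(C)=O)C(C(=O)OCc1ccccc1)C(=O)OCc1ccccc1
F3 | step 7 | benzyl 6-{(R)-13-(benzyloxy)-2-[(tert-butyldiphenylsilyl)oxy]tridecyl}-2,4-bis[(trimethylsilyl)oxy]cyclohexa-1,3-diene-1-carboxylate | CC(C)(C)[Si](c1ccccc1)(c1ccccc1)O[C@H](CCCCCCCCCCCOCc1ccccc1)CC1CC(O[Si](C)(C)C)=CC(O[Si](C)(C)C)=C1C(=O)OCc1ccccc1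
F4 | step 7 | benzyl 6-{(R)-13-(benzyloxy)-2-[(tert-butyldiphenylsilyl)oxy]tridecyl}-2,4-bis[(trimethylsilyl)oxy]benzoate | CC(C)(C)[Si](c1ccccc1)(c1ccccc1)O[C@H](CCCCCCCCCCCOCc1ccccc1)Cc1cc(O[Si](C)(C)C)cc(O[Si](C)(C)C)c1C(=O)OCc1ccccc1
F5 | step 9 | benzyl 6-[(R)-13-(benzyloxy)-2-hydroxytridecyl]-2,4-dihydroxybenzoate | O[C@H](CCCCCCCCCCCOCc1ccccc1)Cc1cc(O)cc(O)c1C(=O)OCc1ccccc1
F6 | step 9 | benzyl 2,4-diacetoxy-6-[(R)-2-acetoxy-13-(benzyloxy)tridecyl]benzoate | CC(=O)O[C@H](CCCCCCCCCCCOCc1ccccc1)Cc1cc(OC(C)=O)cc(OC(C)=O)c1C(=O)OCc1ccccc1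
F7 | step 9 | benzyl 6-[(R)-2-acetoxy-13-(benzyloxy)tridecyl]-2,4-dihydroxybenzoate | CC(=O)O[C@H](CCCCCCCCCCCOCc1ccccc1)Cc1cc(O)cc(O)c1C(=O)OCc1ccccc1
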